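**Retrosynthetic overview**
- The strategy rests on ring A: the free C5–OH is para to C8–OMe, C6–H and C7–OMe lie between them, and the C4a=C8a edge belongs to ring C. This is the hydroquinone-monoether pattern that a 3,4-dimethoxy-4-alkenylcyclobut-2-enone with hydrogen at C2 gives on ring expansion (C=O → C5–OH, C2–H → C6, C3–OMe → C7, C4–OMe → C8).
- Last disconnection: the C4a–C5 bond, back to a 3,4-dimethoxycyclobutenone that carries a 4-oxo-4H-pyran-2-yl group at C4 (forward: 4π opening, then 6π closure).
- Before that: the C8–C8a bond, from a 6-metalated 2-(2,3-dimethoxyphenyl)-4-pyranone and methyl semisquarate (from dimethyl squarate), followed by O-methylation of the carbinol.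
- Ring C: the 2-aryl-4-pyranone comes from 2,3-dimethoxybenzoyl chloride and (E)-4-methoxybut-3-en-2-one by enolate C-acylation and acid cyclization.
- Ring order: ring B is bought, ring C is closed second, ring A is closed last.

Key step: step 7

Assumption: compounds 1, 2 and 7 are bought; the carbinol carbon of 11 and 12 forms racemic, which is without consequence because it becomes the planar C8 of the target.

Step 1
Reactants: 1 2,3-dimethoxybenzoyl chloride; 2 (E)-4-methoxybut-3-en-2-one
Product: 4 (E)-1-(2,3-dimethoxyphenyl)-5-methoxypent-4-ene-1,3-dione, via lithium enolate 3 (not isolated)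
Conditions: 2 (2.1 equiv), LiN(SiMe3)2 (2.1 equiv), THF, −78 °C; then 1 (1.0 equiv), −78 °C; aq NH4Cl
Reagents that add atoms: none
Why: Claisen-type C-acylation of the kinetic lithium dienolate (the methyl group is the only enolizable position of 2) by the aroyl chloride should give the β-diketone, with the second equivalent of enolate converting the product into its chelated lithium enolate and so blocking a second acylation.

Step 2
Reactants: 4 (E)-1-(2,3-dimethoxyphenyl)-5-methoxypent-4-ene-1,3-dione
Product: 6 2-(2,3-dimethoxyphenyl)-4H-pyran-4-one, via methoxydihydropyranone 5 (not isolated)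
Conditions: CF3CO2H (3 equiv), CH2Cl2, rt
Reagents that add atoms: none
Why: Acid-catalysed 6-endo oxa-Michael addition of the aryl-ketone enol oxygen to the β-methoxyenone, followed by β-elimination of methanol, is the standard closure of 2-substituted 4-pyranones and is driven by formation of the cross-conjugated pyranone.

Step 3
Reactants: 7 dimethyl squarate
Product: 8 4-hydroxy-2,3-dimethoxycyclobut-2-en-1-one (racemic)
Conditions: LiAlH(OtBu)3 (1.05 equiv), THF, −78 → −20 °C; cold 1 M HCl; crude product used directly
Reagents that add atoms: none
Why: 1,2-Reduction by the bulky, mild alkoxyaluminium hydride should stop after one carbonyl, because the aluminium alkoxide of the resulting vinylogous ester is far less electrophilic than the squarate; the new carbinol centre is racemic and is destroyed in step 4.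

Step 4
Reactants: 8 4-hydroxy-2,3-dimethoxycyclobut-2-en-1-one
Product: 9 3-methoxycyclobut-3-ene-1,2-dione (methyl semisquarate)
Conditions: conc. HCl (cat.), CH2Cl2, rt; Na2SO4; quick filtration through silica
Reagents that add atoms: water (O)
Why: Acid-induced allylic transposition (ionization of the carbinol to the methoxy-stabilized cyclobutenyl cation, capture by water at the methoxy-bearing terminus, and collapse of the hemiketal with loss of methanol) should restore the 1,2-dione, as in the hydrolytic rearrangement of organolithium adducts of squarates.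

Step 5
Reactants: 6 2-(2,3-dimethoxyphenyl)-4H-pyran-4-one; 9 3-methoxycyclobut-3-ene-1,2-dione
Product: 11 4-hydroxy-3-methoxy-4-[6-(2,3-dimethoxyphenyl)-4-oxo-4H-pyran-2-yl]cyclobut-2-en-1-one (racemic), via 6-lithiopyranone 10 (not isolated)
Conditions: lithium 2,2,6,6-tetramethylpiperidide (1.1 equiv, made from 2,2,6,6-tetramethylpiperidine and n-BuLi), THF, −78 °C, 6 added slowly, 15 min; then 9 (1.3 equiv) in THF, −78 °C; aq NH4Cl at −78 °C; Et3N-deactivated silica
Reagents that add atoms: none
Why: Deprotonation by the hindered lithium amide should remove the most acidic ring proton, the sp2 C6–H next to the ring oxygen (as in the known C2 lithiation of chromones), and the vinyllithium should then add 1,2 to the carbonyl of 9 attached to the methoxy-bearing carbon, the other carbonyl being deactivated as a vinylogous ester; the quaternary carbinol centre forms racemic and needs no control.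

Step 6
Reactants: 11 4-hydroxy-3-methoxy-4-[6-(2,3-dimethoxyphenyl)-4-oxo-4H-pyran-2-yl]cyclobut-2-en-1-one
Product: 12 3,4-dimethoxy-4-[6-(2,3-dimethoxyphenyl)-4-oxo-4H-pyran-2-yl]cyclobut-2-en-1-one (racemic)
Conditions: Ag2O (3 equiv), MeI (15 equiv), K2CO3, MeCN, rt, dark
Reagents that add atoms: iodomethane (CI)
Why: Purdie-type methylation, in which silver-assisted activation of iodomethane alkylates the neutral tertiary alcohol under nearly neutral conditions, is the standard etherification of 4-hydroxycyclobutenones and should leave the pyranone carbonyl, the enol ether and the strained ketone untouched.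

Step 7
Reactants: 12 3,4-dimethoxy-4-[6-(2,3-dimethoxyphenyl)-4-oxo-4H-pyran-2-yl]cyclobut-2-en-1-one
Product: 15 5-hydroxy-2',3',7,8-tetramethoxyflavone, via dienylketene 13 (not isolated), via 4aH-chromene-4,5-dione 14 (not isolated)
Conditions: degassed p-xylene (0.02 M), 138 °C, argon
Reagents that add atoms: none
Why: Heating should open the cyclobutenone by conrotatory 4π electrocyclic cleavage of its C1–C4 bond to the (Z)-dienylketene 13, which closes by thermal 6π electrocyclization between the ketene carbon and the pyranone C–H carbon beside the attachment carbon (new C4a–C5 bond) to dione 14, whose doubly activated C4a–H then enolizes irreversibly to the hydrogen-bonded phenol. The closest known reaction is the Moore rearrangement of 4-alkenyl-, 4-aryl- and 4-heteroaryl-4-alkoxycyclobutenones to hydroquinone monoethers; here a C=C bond of a 4-pyranone takes the place of the alkenyl partner, which is the same reaction type with a new 2π component. Ring A is closed by a six-membered, all-carbon, disrotatory 6π electrocyclization whose six atoms are the four cyclobutenone carbons and the two pyranone carbons. The only new stereocentre, C4a of 14, is transient and is erased by tautomerization, and the racemic carbinol carbon of 12 becomes the planar C8. Two selectivities are needed: torquoselectivity, secured by the donor methoxy group at C4, which rotates outward and so turns the pyranonyl group inward toward the ketene, and regioselectivity of closure, secured because the attachment carbon has the ring oxygen on its other side, leaving one carbon terminus, which as the nucleophilic β-carbon of the ring enol ether matches the electrophilic ketene carbon. The isomerization should deliver the free C5–OH and the 7,8-dimethoxy pattern directly, with high dilution limiting ketene dimerization and acylation of the product phenol.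

**Compound list**
1 | 2,3-dimethoxybenzoyl chloride | COc1cccc(C(=O)Cl)c1OC | starting material
2 | (E)-4-methoxybut-3-en-2-one | CO/C=C/C(C)=O | starting material
3 | lithium (E)-4-methoxybuta-1,3-dien-2-olate | CO/C=C/C(=C)O[Li] | intermediate (not isolated)
4 | (E)-1-(2,3-dimethoxyphenyl)-5-methoxypent-4-ene-1,3-dione | CO/C=C/C(=O)CC(=O)c1cccc(OC)c1OC | intermediate
5 | 6-(2,3-dimethoxyphenyl)-2-methoxy-2,3-dihydro-4H-pyran-4-one (racemic) | COC1CC(=O)C=C(c2cccc(OC)c2OC)O1 | intermediate (not isolated)
6 | 2-(2,3-dimethoxyphenyl)-4H-pyran-4-one | COc1cccc(-c2cc(=O)cco2)c1OC | intermediate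
7 | dimethyl squarate (3,4-dimethoxycyclobut-3-ene-1,2-dione) | COC1=C(OC)C(=O)C1=O | starting material
8 | 4-hydroxy-2,3-dimethoxycyclobut-2-en-1-one (racemic) | COC1=C(OC)C(=O)C1O | intermediate
9 | 3-methoxycyclobut-3-ene-1,2-dione (methyl semisquarate) | COC1=CC(=O)C1=O | intermediate
10 | [6-(2,3-dimethoxyphenyl)-4-oxo-4H-pyran-2-yl]lithium | [Li]c1cc(=O)cc(-c2cccc(OC)c2OC)o1 | intermediate (not isolated)
11 | 4-hydroxy-3-methoxy-4-[6-(2,3-dimethoxyphenyl)-4-oxo-4H-pyran-2-yl]cyclobut-2-en-1-one (racemic) | COC1=CC(=O)C1(O)c1cc(=O)cc(-c2cccc(OC)c2OC)o1 | intermediate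
12 | 3,4-dimethoxy-4-[6-(2,3-dimethoxyphenyl)-4-oxo-4H-pyran-2-yl]cyclobut-2-en-1-one (racemic) | COC1=CC(=O)C1(OC)c1cc(=O)cc(-c2cccc(OC)c2OC)o1 | intermediate
13 | (Z)-3,4-dimethoxy-4-[6-(2,3-dimethoxyphenyl)-4-oxo-4H-pyran-2-yl]buta-1,3-dien-1-one | O=C=C/C(OC)=C(/OC)c1cc(=O)cc(-c2cccc(OC)c2OC)o1 | intermediate (not isolated)
14 | 2-(2,3-dimethoxyphenyl)-7,8-dimethoxy-4aH-chromene-4,5-dione (racemic) | COC1=CC(=O)C2C(=O)C=C(c3cccc(OC)c3OC)OC2=C1OC | intermediate (not isolated)
15 | 5-hydroxy-2',3',7,8-tetramethoxyflavone | COc1cccc(-c2cc(=O)c3c(O)cc(OC)c(OC)c3o2)c1OC | target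

**Totals**
Total step count: 7.
Longest linear sequence: 5 steps (steps 1, 2, 5, 6, 7; the squarate branch, steps 3, 4, 5, 6, 7, is equally long).

**Steps most likely to fail**

1. Step 7 (key step). The dienylketene may engage the electron-poor, partly aromatic pyranone double bond too slowly, so that the unsubstituted ketene is lost to dimerization, to adventitious nucleophiles or to slow decomposition. The fallback uses known chemistry, sets out from 1 and comes back at 15. Acylation of purchased 2'-hydroxy-3',4',6'-trimethoxyacetophenone F1 with 1 (pyridine, rt) should give 2-acetyl-3,5,6-trimethoxyphenyl 2,3-dimethoxybenzoate F2. Baker–Venkataraman rearrangement (KOH, pyridine, 50 °C) should give 1-(2,3-dimethoxyphenyl)-3-(2-hydroxy-3,4,6-trimethoxyphenyl)propane-1,3-dione F3. Cyclodehydration (H2SO4, AcOH, 100 °C) should give 2',3',5,7,8-pentamethoxyflavone F4. BCl3 (CH2Cl2, −78 → 0 °C) should then cleave only the 5-methoxy group, which chelates boron together with the C4 carbonyl, to give 15.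

2. Step 5. The lithiated pyranone may add in conjugate fashion to pyranone not yet metalated, may decompose before it meets the electrophile, or residual amide may consume the semisquarate; deprotonation at another ring position would also go unnoticed until late. The fallback sets out from 6 and comes back at 11. Deprotonation of 6 with lithium 2,2,6,6-tetramethylpiperidide in the presence of ZnCl2·TMEDA (THF, −78 °C) should trap each carbanion as it forms, as [6-(2,3-dimethoxyphenyl)-4-oxo-4H-pyran-2-yl]zinc chloride F5. Iodinolysis (I2) should give the isolable 2-(2,3-dimethoxyphenyl)-6-iodo-4H-pyran-4-one F6, which can be purified free of any regioisomer. Iodine–magnesium exchange (iPrMgCl·LiCl, THF, −78 °C) should then give [6-(2,3-dimethoxyphenyl)-4-oxo-4H-pyran-2-yl]magnesium chloride F7 in the absence of amine, amide and free pyranone C–H, and its addition to 9 at −78 °C should give 11.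

3. Step 6. Etherification of the hindered tertiary carbinol is slow, and acid- or silver-promoted ionization with loss of methanol, or base-induced ring opening, may overtake it. The fallback sets out from 11 and comes back at 15. The free carbinol 11 is heated as in step 7 (p-xylene, 138 °C, argon); the same ring expansion of a 4-hydroxycyclobutenone should give the hydroquinone 5,8-dihydroxy-2',3',7-trimethoxyflavone F8, kept under argon to avoid oxidation to the quinone. Me2SO4 (1.05 equiv), K2CO3, acetone, rt should then methylate the free 8-OH and spare the 5-OH, which is hydrogen-bonded to the C4 carbonyl, to give 15.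

**Further compounds**
F1 | step 7 | 2'-hydroxy-3',4',6'-trimethoxyacetophenone | CC(=O)c1c(O)c(OC)c(OC)cc1OC
F2 | step 7 | 2-acetyl-3,5,6-trimethoxyphenyl 2,3-dimethoxybenzoate | CC(=O)c1c(OC(=O)c2cccc(OC)c2OC)c(OC)c(OC)cc1OC
F3 | step 7 | 1-(2,3-dimethoxyphenyl)-3-(2-hydroxy-3,4,6-trimethoxyphenyl)propane-1,3-dione | COc1cccc(C(=O)CC(=O)c2c(O)c(OC)c(OC)cc2OC)c1OC
F4 | step 7 | 2',3',5,7,8-pentamethoxyflavone | COc1cccc(-c2cc(=O)c3c(OC)cc(OC)c(OC)c3o2)c1OC
F5 | step 5 | [6-(2,3-dimethoxyphenyl)-4-oxo-4H-pyran-2-yl]zinc chloride | Cl[Zn]c1cc(=O)cc(-c2cccc(OC)c2OC)o1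
F6 | step 5 | 2-(2,3-dimethoxyphenyl)-6-iodo-4H-pyran-4-one | COc1cccc(-c2cc(=O)cc(I)o2)c1OC
F7 | step 5 | [6-(2,3-dimethoxyphenyl)-4-oxo-4H-pyran-2-yl]magnesium chloride | Cl[Mg]c1cc(=O)cc(-c2cccc(OC)c2OC)o1
F8 | step 6 | 5,8-dihydroxy-2',3',7-trimethoxyflavone | COc1cccc(-c2cc(=O)c3c(O)cc(OC)c(O)c3o2)c1OC
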